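**Plan**

- The retrosynthesis first removes three benzyl ethers, then cuts the central oxazole at O1–C5 and N3–C4. That ring is 2,4-disubstituted with hydrogen at C5, so C5 maps onto a CH2Br carbon, C4 onto a ketone carbon, and C2/O1/N3 onto a primary amide.
- The bromomethyl ketone is traced back through hydration of a bromoalkyne, the palmitate C–O bond, and the C1–C(alkyne) bond to a silylacetylene and the open-chain tribenzyl aldehyde of 2-deoxy-L-fucose.
- The amide comes from oxazole-5-carboxylic acid by one-carbon homologation (Arndt–Eistert), so the terminal oxazole is bought intact.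
- Forward order: C6 sugar + C2 alkyne, palmitate onto the only free hydroxyl, alkyne to bromomethyl ketone, closure of the central oxazole (the only ring made), then hydrogenolysis.
- Stereochemistry: C3, C4 and C5 are taken unchanged from 2-deoxy-L-fucose (3S,4R,5S). C1 (R) is set by Noyori transfer hydrogenation of the ynone with the (R,R)-catalyst.

Key step: step 12

Remark: 2-deoxy-L-fucose is drawn open-chain although it is supplied as the pyranose hemiacetal, which reacts through this form; chain atoms are called C1 (ester carbinol) to C6 (methyl) throughout.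

**Route**

Step 1
Reactants: 1 2-deoxy-L-fucose (2,6-dideoxy-L-lyxo-hexose)
Product: 2 2-deoxy-L-fucose diethyl dithioacetal, (2S,3R,4S)-6,6-bis(ethylsulfanyl)hexane-2,3,4-triol
Conditions: EtSH, conc. aq. HCl, 0 °C
Reagents that add atoms: ethanethiol CCS
Why: Fischer dithioacetalisation; a 2-deoxy aldose opens easily under acid and is trapped by the thiol as the acyclic dithioacetal, which masks C1 and leaves O3, O4 and O5 free without touching a stereocentre.

Step 2
Reactants: 2 2-deoxy-L-fucose diethyl dithioacetal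
Product: 3 3,4,5-tri-O-benzyl-2-deoxy-L-fucose diethyl dithioacetal
Conditions: NaH, BnBr, Bu4NI (cat.), DMF, 0 °C → rt
Reagents that add atoms: benzyl bromide BrCc1ccccc1
Why: Williamson etherification of the three secondary hydroxyls, which a dithioacetal tolerates and which involves no C–O bond at a stereocentre.

Step 3
Reactants: 3 3,4,5-tri-O-benzyl-2-deoxy-L-fucose diethyl dithioacetal
Product: 4 3,4,5-tri-O-benzyl-2-deoxy-aldehydo-L-fucose, (3S,4R,5S)-3,4,5-tris(benzyloxy)hexanal
Conditions: I2, NaHCO3, acetone/H2O, 0 °C → rt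
Reagents that add atoms: water O
Why: Iodine-mediated oxidative hydrolysis of the dithioacetal (sulfur activation, then water) should release the aldehyde, with the bicarbonate buffer mild enough to avoid β-elimination of the C3 benzyloxy group.

Step 4
Reactants: 4 (3S,4R,5S)-3,4,5-tris(benzyloxy)hexanal, 5 ethynyltrimethylsilane
Product: 7 (5S,6R,7S)-5,6,7-tris(benzyloxy)-1-(trimethylsilyl)oct-1-yn-3-ol (both C3 epimers), via lithium (trimethylsilyl)acetylide 6 (not isolated)
Conditions: n-BuLi, THF, −78 °C; then 4, −78 °C; aq. NH4Cl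
Reagents that add atoms: none
Why: 1,2-Addition of a lithium acetylide to the aldehyde at low temperature; the new carbinol centre is not controlled, which is acceptable because the next step erases it.

Step 5
Reactants: 7 (5S,6R,7S)-5,6,7-tris(benzyloxy)-1-(trimethylsilyl)oct-1-yn-3-ol (both C3 epimers)
Product: 8 (5S,6R,7S)-5,6,7-tris(benzyloxy)-1-(trimethylsilyl)oct-1-yn-3-one
Conditions: Dess–Martin periodinane, NaHCO3, CH2Cl2, 0 °C → rt
Reagents that add atoms: none
Why: Dess–Martin oxidation of a propargylic alcohol under buffered, non-basic conditions should converge both epimers on one ynone without eliminating the β-benzyloxy group.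

Step 6
Reactants: 8 (5S,6R,7S)-5,6,7-tris(benzyloxy)-1-(trimethylsilyl)oct-1-yn-3-one
Product: 9 (3R,5S,6R,7S)-5,6,7-tris(benzyloxy)-1-(trimethylsilyl)oct-1-yn-3-ol
Conditions: Ru[(R,R)-TsDPEN](p-cymene) (cat.), i-PrOH, rt
Reagents that add atoms: none
Why: Noyori asymmetric transfer hydrogenation of an α,β-acetylenic ketone; the alkyne takes the place the aryl group has in aryl ketone reductions, so the (R,R)-catalyst is expected to deliver hydride under reagent control to give the (R)-carbinol, and the base-free medium spares the β-alkoxy ketone.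

Step 7
Reactants: 9 (3R,5S,6R,7S)-5,6,7-tris(benzyloxy)-1-(trimethylsilyl)oct-1-yn-3-ol, 10 palmitoyl chloride
Product: 11 (3R,5S,6R,7S)-5,6,7-tris(benzyloxy)-1-(trimethylsilyl)oct-1-yn-3-yl hexadecanoate
Conditions: pyridine, DMAP (cat.), CH2Cl2, 0 °C → rt
Reagents that add atoms: none
Why: DMAP-catalysed acylation of the only free hydroxyl, with retention at C1 because the C–O bond is not broken.

Step 8
Reactants: 11 (3R,5S,6R,7S)-5,6,7-tris(benzyloxy)-1-(trimethylsilyl)oct-1-yn-3-yl hexadecanoate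
Product: 12 (3R,5S,6R,7S)-5,6,7-tris(benzyloxy)-1-bromooct-1-yn-3-yl hexadecanoate
Conditions: NBS, AgNO3 (cat.), acetone, rt, dark
Reagents that add atoms: N-bromosuccinimide O=C1CCC(=O)N1Br
Why: Silver-catalysed bromodesilylation; Ag(I) turns the alkynylsilane into a silver acetylide that NBS brominates, and the ester and benzyl ethers are inert in the dark at room temperature.

Step 9
Reactants: 12 (3R,5S,6R,7S)-5,6,7-tris(benzyloxy)-1-bromooct-1-yn-3-yl hexadecanoate
Product: 13 (3R,5S,6R,7S)-5,6,7-tris(benzyloxy)-1-bromo-2-oxooctan-3-yl hexadecanoate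
Conditions: Ph3PAuCl (cat.), AgSbF6 (cat.), 1,4-dioxane/H2O, rt
Reagents that add atoms: water O
Why: Gold(I)-catalysed hydration of a 1-bromoalkyne, steered by 5-exo-dig attack of the palmitate carbonyl oxygen on the activated alkyne; water opens the resulting dioxolenium ion so that the ketone falls on C2 and the bromine-bearing carbon becomes CH2Br, while the C–O bond at the stereocentre is never broken.

Step 10
Reactants: 14 1,3-oxazole-5-carboxylic acid
Product: 16 2-diazo-1-(1,3-oxazol-5-yl)ethan-1-one, via 1,3-oxazole-5-carbonyl chloride 15 (not isolated)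
Conditions: (COCl)2, DMF (cat.), CH2Cl2, 0 °C → rt; concentrate; TMSCHN2, THF/MeCN, 0 °C → rt
Reagents that add atoms: (trimethylsilyl)diazomethane C[Si](C)(C)C=[N+]=[N-]
Why: First stage of an Arndt–Eistert homologation; the acid chloride acylates the diazo carbon and chloride removes the silyl group from the acyldiazonium ion to leave the diazoketone.

Step 11
Reactants: 16 2-diazo-1-(1,3-oxazol-5-yl)ethan-1-one
Product: 18 2-(1,3-oxazol-5-yl)acetamide, via (1,3-oxazol-5-yl)ketene 17 (not isolated)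
Conditions: AgNO3 (cat.), aq. NH3, 1,4-dioxane, 60 °C
Reagents that add atoms: ammonia N
Why: Silver-catalysed Wolff rearrangement; the oxazolyl group migrates to give the ketene, which ammonia traps as the homologated primary amide.

Step 12
Reactants: 13 (3R,5S,6R,7S)-5,6,7-tris(benzyloxy)-1-bromo-2-oxooctan-3-yl hexadecanoate, 18 2-(1,3-oxazol-5-yl)acetamide
Product: 21 (1R,3S,4R,5S)-3,4,5-tris(benzyloxy)-1-{2-[(1,3-oxazol-5-yl)methyl]-1,3-oxazol-4-yl}hexyl hexadecanoate, via O-alkyl imidate 19 (not isolated), via 4-hydroxyoxazoline 20 (not isolated)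
Conditions: AgOTf, 2,6-di-tert-butyl-4-methylpyridine, 4 Å MS, EtOAc, 60 °C, dark (18 in excess)
Reagents that add atoms: none
Why: Blümlein–Lewy (Hantzsch-type) oxazole synthesis: silver(I) pulls bromide from the CH2Br carbon as the amide oxygen of 18 attacks it in an SN2 step, so O1–C5 forms first and gives imidate 19. The imidate nitrogen then adds to the ketone carbonyl in a 5-exo-trig closure (N3–C4), and hydroxyoxazoline 20 loses water under the mild acidity of the pyridinium triflate to aromatise. The closest known reaction type is the silver-promoted condensation of α-bromo ketones with primary carboxamides to 2,4-disubstituted oxazoles. No stereocentre is created; the one at C1, α to the ketone, is the only one at risk and is protected by the absence of any base stronger than the hindered pyridine and by the removal of the ketone once the imidate cyclises. Regiochemistry is fixed by the substrate, since only the bromine-bearing carbon is electrophilic towards oxygen and it carries two hydrogens, which makes it the unsubstituted C5 while the ketone carbon becomes C4. Chemoselectivity for the amide oxygen over the weakly basic oxazole nitrogen rests on the higher nucleophilicity of the carboxamide oxygen and on the excess of 18.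

Step 13
Reactants: 21 (1R,3S,4R,5S)-3,4,5-tris(benzyloxy)-1-{2-[(1,3-oxazol-5-yl)methyl]-1,3-oxazol-4-yl}hexyl hexadecanoate
Product: 22 (1R,3S,4R,5S)-3,4,5-trihydroxy-1-{2-[(1,3-oxazol-5-yl)methyl]-1,3-oxazol-4-yl}hexyl hexadecanoate (target)
Conditions: H2 (1 atm), Pd(OH)2/C, EtOAc/EtOH, rt
Reagents that add atoms: none
Why: Hydrogenolysis of benzyl ethers over Pearlman's catalyst in a neutral medium, which should leave both oxazoles, the ester and all four stereocentres untouched and give no acid or base to drive 1→3 acyl migration.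

**Compound list**

1 | 2-deoxy-L-fucose (2,6-dideoxy-L-lyxo-hexose, open-chain form) | O=CC[C@H](O)[C@H](O)[C@H](C)O | starting material
2 | 2-deoxy-L-fucose diethyl dithioacetal | CCSC(SCC)C[C@H](O)[C@H](O)[C@H](C)O | intermediate
3 | 3,4,5-tri-O-benzyl-2-deoxy-L-fucose diethyl dithioacetal | CCSC(SCC)C[C@H](OCc1ccccc1)[C@H](OCc1ccccc1)[C@H](C)OCc1ccccc1 | intermediate
4 | (3S,4R,5S)-3,4,5-tris(benzyloxy)hexanal | O=CC[C@H](OCc1ccccc1)[C@H](OCc1ccccc1)[C@H](C)OCc1ccccc1 | intermediate
5 | ethynyltrimethylsilane | C#C[Si](C)(C)C | starting material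
6 | lithium (trimethylsilyl)acetylide | [Li]C#C[Si](C)(C)C | intermediate
7 | (5S,6R,7S)-5,6,7-tris(benzyloxy)-1-(trimethylsilyl)oct-1-yn-3-ol, both C3 epimers | C[Si](C)(C)C#CC(O)C[C@H](OCc1ccccc1)[C@H](OCc1ccccc1)[C@H](C)OCc1ccccc1 | intermediate
8 | (5S,6R,7S)-5,6,7-tris(benzyloxy)-1-(trimethylsilyl)oct-1-yn-3-one | C[Si](C)(C)C#CC(=O)C[C@H](OCc1ccccc1)[C@H](OCc1ccccc1)[C@H](C)OCc1ccccc1 | intermediate
9 | (3R,5S,6R,7S)-5,6,7-tris(benzyloxy)-1-(trimethylsilyl)oct-1-yn-3-ol | O[C@H](C[C@H](OCc1ccccc1)[C@H](OCc1ccccc1)[C@H](C)OCc1ccccc1)C#C[Si](C)(C)C | intermediate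
10 | palmitoyl chloride (hexadecanoyl chloride) | CCCCCCCCCCCCCCCC(=O)Cl | starting material
11 | (3R,5S,6R,7S)-5,6,7-tris(benzyloxy)-1-(trimethylsilyl)oct-1-yn-3-yl hexadecanoate | CCCCCCCCCCCCCCCC(=O)O[C@H](C[C@H](OCc1ccccc1)[C@H](OCc1ccccc1)[C@H](C)OCc1ccccc1)C#C[Si](C)(C)C | intermediate
12 | (3R,5S,6R,7S)-5,6,7-tris(benzyloxy)-1-bromooct-1-yn-3-yl hexadecanoate | CCCCCCCCCCCCCCCC(=O)O[C@H](C[C@H](OCc1ccccc1)[C@H](OCc1ccccc1)[C@H](C)OCc1ccccc1)C#CBr | intermediate
13 | (3R,5S,6R,7S)-5,6,7-tris(benzyloxy)-1-bromo-2-oxooctan-3-yl hexadecanoate | CCCCCCCCCCCCCCCC(=O)O[C@H](C[C@H](OCc1ccccc1)[C@H](OCc1ccccc1)[C@H](C)OCc1ccccc1)C(=O)CBr | intermediate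
14 | 1,3-oxazole-5-carboxylic acid | OC(=O)c1cnco1 | starting material
15 | 1,3-oxazole-5-carbonyl chloride | ClC(=O)c1cnco1 | intermediate
16 | 2-diazo-1-(1,3-oxazol-5-yl)ethan-1-one | [N-]=[N+]=CC(=O)c1cnco1 | intermediate
17 | (1,3-oxazol-5-yl)ketene | O=C=Cc1cnco1 | intermediate
18 | 2-(1,3-oxazol-5-yl)acetamide | NC(=O)Cc1cnco1 | intermediate
19 | O-alkyl imidate: 2-oxoalkyl ester of 2-(oxazol-5-yl)acetimidic acid, formed by displacement of bromide in 13 by the amide oxygen | CCCCCCCCCCCCCCCC(=O)O[C@H](C[C@H](OCc1ccccc1)[C@H](OCc1ccccc1)[C@H](C)OCc1ccccc1)C(=O)COC(=N)Cc1cnco1 | intermediate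
20 | 4-hydroxy-4,5-dihydrooxazole: C4 bears OH and the palmitoyloxy chain, C2 the (oxazol-5-yl)methyl group; both configurations at the new C4 | CCCCCCCCCCCCCCCC(=O)O[C@H](C[C@H](OCc1ccccc1)[C@H](OCc1ccccc1)[C@H](C)OCc1ccccc1)C1(O)COC(Cc2cnco2)=N1 | intermediate
21 | (1R,3S,4R,5S)-3,4,5-tris(benzyloxy)-1-{2-[(1,3-oxazol-5-yl)methyl]-1,3-oxazol-4-yl}hexyl hexadecanoate | CCCCCCCCCCCCCCCC(=O)O[C@H](C[C@H](OCc1ccccc1)[C@H](OCc1ccccc1)[C@H](C)OCc1ccccc1)c1coc(Cc2cnco2)n1 | intermediate
22 | (1R,3S,4R,5S)-3,4,5-trihydroxy-1-{2-[(1,3-oxazol-5-yl)methyl]-1,3-oxazol-4-yl}hexyl hexadecanoate | CCCCCCCCCCCCCCCC(=O)O[C@H](C[C@H](O)[C@H](O)[C@H](C)O)c1coc(Cc2cnco2)n1 | target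

**Step count**

Total step count: 13.
Longest linear sequence: 11 steps (steps 1–9, 12 and 13); the amide branch adds steps 10 and 11.

**Steps most likely to fail**

Step 9. Capture of the gold-bound dioxolenium ion by water may be outrun by 1,2-acyloxy migration to a gold carbene and hence a bromodiene, or the C5 benzyloxy oxygen may add to the activated bromoalkyne. The fallback avoids the bromoalkyne and sets out from 11. Buffered protodesilylation (TBAF, AcOH, THF, 0 °C) should give the terminal alkyne (3R,5S,6R,7S)-5,6,7-tris(benzyloxy)oct-1-yn-3-yl hexadecanoate F1. Ester-assisted gold(I) hydration of this terminal propargylic ester (Ph3PAuCl, AgSbF6, aqueous dioxane) should give the methyl ketone (3R,5S,6R,7S)-5,6,7-tris(benzyloxy)-2-oxooctan-3-yl hexadecanoate F2. Soft enolisation on the methyl side (TMSOTf, Et3N, CH2Cl2, −78 °C) should give the silyl enol ether (3R,5S,6R,7S)-5,6,7-tris(benzyloxy)-2-(trimethylsilyloxy)oct-1-en-3-yl hexadecanoate F3. NBS in THF at −78 °C then brominates the terminal carbon and rejoins the route at 13.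

Step 12. O-alkylation by a weakly nucleophilic carboxamide may be slow enough for three side processes: the neighbouring palmitate carbonyl may take part in the silver-assisted ionisation (acyl transfer), C1 may epimerise through enolisation, or an oxazole nitrogen may be alkylated. The fallback carries a silyl ether at C1 through the ring closure and esterifies afterwards; it sets out from 9.
- TBSCl and imidazole in DMF should give the silyl ether tert-butyl{[(3R,5S,6R,7S)-5,6,7-tris(benzyloxy)-1-(trimethylsilyl)oct-1-yn-3-yl]oxy}dimethylsilane F4.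
- NBS with catalytic AgNO3 should give the bromoalkyne {[(3R,5S,6R,7S)-5,6,7-tris(benzyloxy)-1-bromooct-1-yn-3-yl]oxy}(tert-butyl)dimethylsilane F5.
- Gold(I)-catalysed hydration of the bromoalkyne (XPhosAuNTf2, aqueous dioxane) should give the bromomethyl ketone (3R,5S,6R,7S)-5,6,7-tris(benzyloxy)-1-bromo-3-[(tert-butyldimethylsilyl)oxy]octan-2-one F6.
- Condensation with 18 (AgOTf, hindered pyridine, EtOAc, 60 °C) should close the ring to the oxazole 4-{(1R,3S,4R,5S)-3,4,5-tris(benzyloxy)-1-[(tert-butyldimethylsilyl)oxy]hexyl}-2-[(1,3-oxazol-5-yl)methyl]-1,3-oxazole F7.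
- HF·pyridine in THF should free the alcohol (1R,3S,4R,5S)-3,4,5-tris(benzyloxy)-1-{2-[(1,3-oxazol-5-yl)methyl]-1,3-oxazol-4-yl}hexan-1-ol F8.
- Acylation with palmitoyl chloride 10 (pyridine, DMAP, CH2Cl2) returns to the route at 21.

Step 13. Reductive cleavage of the oxazole-activated C1–O ester bond may compete with debenzylation, the catalyst may be slowed by coordination of the two oxazoles, and long reaction times invite acyl migration from O1 to O3. The fallback is a non-reductive, Lewis-acid ether cleavage that sets out from 21: BCl3 with pentamethylbenzene as cation scavenger in CH2Cl2 at −78 °C, quenched cold with methanol, should give 22 directly. This detour makes no compound outside the compound list (F0).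

**Further compounds**

F1 | step 9 | (3R,5S,6R,7S)-5,6,7-tris(benzyloxy)oct-1-yn-3-yl hexadecanoate | CCCCCCCCCCCCCCCC(=O)O[C@H](C[C@H](OCc1ccccc1)[C@H](OCc1ccccc1)[C@H](C)OCc1ccccc1)C#C
F2 | step 9 | (3R,5S,6R,7S)-5,6,7-tris(benzyloxy)-2-oxooctan-3-yl hexadecanoate | CCCCCCCCCCCCCCCC(=O)O[C@H](C[C@H](OCc1ccccc1)[C@H](OCc1ccccc1)[C@H](C)OCc1ccccc1)C(C)=O
F3 | step 9 | (3R,5S,6R,7S)-5,6,7-tris(benzyloxy)-2-(trimethylsilyloxy)oct-1-en-3-yl hexadecanoate | CCCCCCCCCCCCCCCC(=O)O[C@H](C[C@H](OCc1ccccc1)[C@H](OCc1ccccc1)[C@H](C)OCc1ccccc1)C(=C)O[Si](C)(C)C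
F4 | step 12 | tert-butyl{[(3R,5S,6R,7S)-5,6,7-tris(benzyloxy)-1-(trimethylsilyl)oct-1-yn-3-yl]oxy}dimethylsilane | CC(C)(C)[Si](C)(C)O[C@H](C[C@H](OCc1ccccc1)[C@H](OCc1ccccc1)[C@H](C)OCc1ccccc1)C#C[Si](C)(C)C
F5 | step 12 | {[(3R,5S,6R,7S)-5,6,7-tris(benzyloxy)-1-bromooct-1-yn-3-yl]oxy}(tert-butyl)dimethylsilane | CC(C)(C)[Si](C)(C)O[C@H](C[C@H](OCc1ccccc1)[C@H](OCc1ccccc1)[C@H](C)OCc1ccccc1)C#CBr
F6 | step 12 | (3R,5S,6R,7S)-5,6,7-tris(benzyloxy)-1-bromo-3-[(tert-butyldimethylsilyl)oxy]octan-2-one | CC(C)(C)[Si](C)(C)O[C@H](C[C@H](OCc1ccccc1)[C@H](OCc1ccccc1)[C@H](C)OCc1ccccc1)C(=O)CBr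
F7 | step 12 | 4-{(1R,3S,4R,5S)-3,4,5-tris(benzyloxy)-1-[(tert-butyldimethylsilyl)oxy]hexyl}-2-[(1,3-oxazol-5-yl)methyl]-1,3-oxazole | CC(C)(C)[Si](C)(C)O[C@H](C[C@H](OCc1ccccc1)[C@H](OCc1ccccc1)[C@H](C)OCc1ccccc1)c1coc(Cc2cnco2)n1
F8 | step 12 | (1R,3S,4R,5S)-3,4,5-tris(benzyloxy)-1-{2-[(1,3-oxazol-5-yl)methyl]-1,3-oxazol-4-yl}hexan-1-ol | O[C@H](C[C@H](OCc1ccccc1)[C@H](OCc1ccccc1)[C@H](C)OCc1ccccc1)c1coc(Cc2cnco2)n1
F0 | step 13 | none | none
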